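Multiply charge by time.

| flask | starting material | partner | second reagent | remark | time |
|---|---|---|---|---|---|
| larch | 0.070 M (fed, over 0.60 s) | 1.5 equiv | 0.80 equiv | run made earlier; the fed solution adds 0.10 times the starting volume |  |
| ash | 0.11 M (fed, over 0.60 s) | 1.5 equiv | 0.80 equiv | run made earlier; the fed solution adds 0.10 times the starting volume |  |
| flask | 0.050 M (fed, over 0.60 s) | 1.50 equiv | 0.800 equiv | the fed solution adds 0.10 times the starting volume | 6.0 min |

| run | time / min | target / % | starting material / % |
|---|---|---|---|
| larch | 0.333 | 22.7 | 16.2 |
| larch | 0.833 | 29.1 | 3.1 |
| larch | 2.00 | 26.4 | 0.5 |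
| larch | 6.00 | 10.9 | 1.6 |
| ash | 0.333 | 30.0 | 8.4 |
| ash | 0.833 | 32.6 | 0 |
| ash | 2.00 | 21.2 | 1.7 |
| ash | 6.00 | 7.6 | 0.1 |

(scatter of a reading: 1 percentage point)

* the best time, 6.0 min at the latest, for target
* the amount of target, in percent of the starting material charged, at that time

At fixed equivalents, a step with two reactants runs on [starting material] as charged multiplied by time, so runs at different charges can share one clock. The steps intermediate to side product B and second reagent to dormant form have one reactant and stay off that clock, so you should treat it as approximate. Take the top product 3.50 M·s, the charge times the time of the highest target reading in larch. It is a reading, from coarse sampling. The ash run fits the clock: at a product of 2.20 M·s it shows 8.4% starting material, between larch's 16.2% at 1.40 M·s and 3.1% at 3.50 M·s.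

By that clock this flask has its top at 1.17 min. My ladder for this flask starts below that with the feed, which ends at 0.60 s, far sooner than the top, so you can treat it as one shot. The next rung is that top. Larch's fall in target from 2.00 min to 6.00 min, scaled by charge, gives a loss rate of 0.158 min⁻¹. That is a loss time of 6.33 min, longer than the rise and close to the limit of 6.0 min. So the best time lies inside the limit, with a slow decline after it.

The forecast gives 1.2 min and 26%: “The peak is broad, so its time is less certain than its height.” My reckoning gives a time and no height.

The flask gives 1.16 min and 27.1%, so the forecast is right on both within the tolerance set on the questions.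

    starting material + partner → intermediate (k = 0.940 L mol⁻¹ s⁻¹)
    second reagent + intermediate → target (k = 2.60 L mol⁻¹ s⁻¹)
    starting material + second reagent → side product A (k = 0.860 L mol⁻¹ s⁻¹)
    intermediate → side product B (k = 0.0370 s⁻¹)
    second reagent ⇌ dormant form (K = 0.420, k = 0.0400 s⁻¹)
    partner + target → over-reaction product (k = 0.0990 L mol⁻¹ s⁻¹)

Charge times best time is 3.48 M·s, level with 3.50 M·s. So the limit of 6.0 min stands at 5.14 top products in this flask. A neighbour charged at 0.20 M, with equivalents and time held, reaches 20.6 top products by the same limit, so it should be far past its top. Its best is 34.8%, yet it ends with 3.76% target against 13.4% in the flask, and its over-reaction product stands at 45.4%.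

The numbers in the tables were computed with made-up constants, noise included.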